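The synthesis rests on the C8–C9 bond. This is the sp2–sp2 link between the C7=C8 arm on bridgehead C6 of the 7-oxabicyclo[2.2.1]heptane (ring A) and a C29 polyenyl iodide that already carries the trihydroxycyclohexane (ring B). In ring A the exo C5 hydroxyl is cis to the C3–O–C6 bridge, which indicates net retention at C6. One charge of zerovalent palladium therefore does two jobs. It first converts a monocyclic C11 syn-3-hydroxy-5,6-epoxide, bearing an (E)-2-stannylvinyl group on C6, into the bridged ether by double inversion. It then couples C8 with the unprotected iodide. The ethynyl analogue of that epoxide gives ring B by hydrolysis at C5, so both ends come from one enynol.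

Key step: step 15

Remark: carotenoid numbering is used (ring A C1–C6, chain C7–C15, primed numbers for the half ending in ring B), and (2E,4E,6E)-2,7-dimethylocta-2,4,6-trienedial is taken as a commercial carotenoid building block.

Step 1
Reactants: 1 ketoisophorone (2,6,6-trimethylcyclohex-2-ene-1,4-dione)
Product: 2 (4R)-4-hydroxy-2,6,6-trimethylcyclohex-2-en-1-one
Conditions: RuCl[(R,R)-TsDPEN](p-cymene) (0.5 mol %), KOt-Bu (1 mol %), i-PrOH, rt
Reagents that add atoms: none
Why: Noyori asymmetric transfer hydrogenation reduces only the unhindered C4 carbonyl (the other is flanked by three methyl groups), and with the alkenyl flank in the place of the aryl group of the usual model the (R,R)-ligand should set the R carbinol centre that becomes C3 and C3'.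

Step 2
Reactants: 2 (4R)-4-hydroxy-2,6,6-trimethylcyclohex-2-en-1-one
Product: 3 (4R)-4-(tert-butyldimethylsilyloxy)-2,6,6-trimethylcyclohex-2-en-1-one
Conditions: TBSCl, imidazole, DMF, rt
Reagents that add atoms: tert-butyldimethylsilyl chloride, CC(C)(C)[Si](C)(C)Cl
Why: Routine silyl ether formation masks the only acidic proton before the hydride and triflation steps and leaves the stereocentre untouched.

Step 3
Reactants: 3 (4R)-4-(tert-butyldimethylsilyloxy)-2,6,6-trimethylcyclohex-2-en-1-one
Product: 5 (4S)-4-(tert-butyldimethylsilyloxy)-2,6,6-trimethylcyclohex-1-en-1-yl trifluoromethanesulfonate, via lithium enolate 4 (not isolated)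
Conditions: LiBH(s-Bu)3 (1.1 equiv), THF, −78 °C; then PhNTf2, −78 °C to rt
Reagents that add atoms: N-phenylbis(trifluoromethanesulfonimide), O=S(=O)(N(c1ccccc1)S(=O)(=O)C(F)(F)F)C(F)(F)F
Why: The bulky borohydride adds hydride 1,4 to the β-unsubstituted enone, whose carbonyl is shielded by three α-methyl groups, and O-triflation of the regiodefined enolate gives the tetrasubstituted C5=C6 enol triflate without touching C3 (the descriptor changes only through the priority rules).

Step 4
Reactants: 5 (4S)-4-(tert-butyldimethylsilyloxy)-2,6,6-trimethylcyclohex-1-en-1-yl trifluoromethanesulfonate; 6 trimethylsilylacetylene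
Product: 7 tert-butyldimethyl{[(1S)-3,5,5-trimethyl-4-(trimethylsilylethynyl)cyclohex-3-en-1-yl]oxy}silane
Conditions: PdCl2(PPh3)2 (5 mol %), CuI (10 mol %), Et3N, DMF, 60 °C
Reagents that add atoms: none
Why: Sonogashira coupling of the enol triflate places C7 and C8 on C6 regiospecifically, so that no dehydration of uncertain regiochemistry is needed.

Step 5
Reactants: 7 tert-butyldimethyl{[(1S)-3,5,5-trimethyl-4-(trimethylsilylethynyl)cyclohex-3-en-1-yl]oxy}silane
Product: 8 (1S)-4-ethynyl-3,5,5-trimethylcyclohex-3-en-1-ol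
Conditions: TBAF (2.5 equiv), THF, 0 °C to rt
Reagents that add atoms: none
Why: Fluoride cleaves the O–Si and the alkynyl C–Si bond in one desilylation and gives the enynol from which both end groups branch.

Step 6
Reactants: 8 (1S)-4-ethynyl-3,5,5-trimethylcyclohex-3-en-1-ol
Product: 9 (1R,3R,6R)-6-ethynyl-1,5,5-trimethyl-7-oxabicyclo[4.1.0]heptan-3-ol (epoxide oxygen cis to the hydroxyl)
Conditions: VO(acac)2 (5 mol %), t-BuOOH (decane solution), CH2Cl2, 0 °C to rt
Reagents that add atoms: tert-butyl hydroperoxide, CC(C)(C)OO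
Why: Vanadium-catalysed hydroxyl-directed epoxidation of the homoallylic cyclohexenol delivers oxygen to the face of C5=C6 that carries the C3 hydroxyl, which sets C5 and C6, and the alkyne is inert.

Step 7
Reactants: 9 (1R,3R,6R)-6-ethynyl-1,5,5-trimethyl-7-oxabicyclo[4.1.0]heptan-3-ol
Product: 10 (1R,2S,4R)-1-ethynyl-2,6,6-trimethylcyclohexane-1,2,4-triol (1-OH and 4-OH cis, 2-OH trans to both)
Conditions: HClO4 (cat.), THF/H2O, 0 °C to rt
Reagents that add atoms: water, O
Why: In this acid-catalysed epoxide hydrolysis the ethynyl group disfavours positive charge at C6, so water attacks the tertiary C5 from the face opposite the oxygen in a trans-diaxial opening, which inverts C5, keeps the C6–O bond and gives the 5,6-trans-diol with the C6 hydroxyl cis to the C3 hydroxyl.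

Step 8
Reactants: 10 (1R,2S,4R)-1-ethynyl-2,6,6-trimethylcyclohexane-1,2,4-triol
Product: 11 (1S,2S,4R)-2,6,6-trimethyl-1-[(E)-2-(tributylstannyl)ethenyl]cyclohexane-1,2,4-triol
Conditions: Bu3SnH, PdCl2(PPh3)2 (2 mol %), THF, 0 °C to rt
Reagents that add atoms: tributyltin hydride, CCCC[SnH](CCCC)CCCC
Why: Palladium-catalysed hydrostannation adds H and Sn syn, and the quaternary propargylic C6' sends tin to the terminal C8', which gives the E-alkenylstannane in the presence of the free hydroxyls.

Step 9
Reactants: 8 (1S)-4-ethynyl-3,5,5-trimethylcyclohex-3-en-1-ol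
Product: 12 (1S)-3,5,5-trimethyl-4-[(E)-2-(tributylstannyl)ethenyl]cyclohex-3-en-1-ol
Conditions: Bu3SnH, PdCl2(PPh3)2 (2 mol %), THF, 0 °C to rt
Reagents that add atoms: tributyltin hydride, CCCC[SnH](CCCC)CCCC
Why: Palladium-catalysed syn-hydrostannation of the terminal alkyne places tin on C8, away from the tetrasubstituted ring alkene and the geminal methyl groups, and gives the E-dienylstannane.

Step 10
Reactants: 12 (1S)-3,5,5-trimethyl-4-[(E)-2-(tributylstannyl)ethenyl]cyclohex-3-en-1-ol
Product: 13 (1R,3R,6S)-1,5,5-trimethyl-6-[(E)-2-(tributylstannyl)ethenyl]-7-oxabicyclo[4.1.0]heptan-3-ol (epoxide oxygen cis to the hydroxyl)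
Conditions: VO(acac)2 (5 mol %), t-BuOOH (decane solution), 2,6-lutidine (10 mol %), CH2Cl2, 0 °C; Et3N-deactivated silica
Reagents that add atoms: tert-butyl hydroperoxide, CC(C)(C)OO
Why: The same hydroxyl-directed vanadium epoxidation reaches only the homoallylic ring alkene C5=C6 on the face of the C3 hydroxyl, which sets C5 and C6, while the remote alkenylstannane is neither bound to the catalyst nor attacked by the neutral hydroperoxide.

Step 11
Reactants: 14 but-2-yn-1-ol
Product: 16 (E)-3-iodobut-2-en-1-ol, via alkenylzirconocene 15 (not isolated)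
Conditions: Cp2Zr(H)Cl (2.2 equiv), THF, rt, dark; then I2, 0 °C
Reagents that add atoms: iodine, II
Why: In this hydrozirconation–iodinolysis the first equivalent turns the hydroxyl into a bulky zirconium alkoxide, the second adds H and Zr syn with zirconium at the methyl-bearing carbon far from that group, and iodine replaces zirconium with retention to give the E-iodide.

Step 12
Reactants: 16 (E)-3-iodobut-2-en-1-ol
Product: 17 diethyl [(E)-3-iodobut-2-en-1-yl]phosphonate
Conditions: P(OEt)3 (3 equiv), ZnI2 (1.5 equiv), THF, reflux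
Reagents that add atoms: triethyl phosphite, CCOP(OCC)OCC
Why: The zinc iodide-mediated Arbuzov-type reaction converts the allylic alcohol directly into the phosphonate at the primary carbon and leaves the alkenyl iodide and its geometry untouched.

Step 13
Reactants: 17 diethyl [(E)-3-iodobut-2-en-1-yl]phosphonate (2.3 equiv); 18 (2E,4E,6E)-2,7-dimethylocta-2,4,6-trienedial
Product: 21 (2E,4E,6E,8E,10E,12E,14E)-2,15-diiodo-6,11-dimethylhexadeca-2,4,6,8,10,12,14-heptaene, via phosphonate anion 19 (not isolated), via iodopentaenal 20 (not isolated)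
Conditions: NaN(SiMe3)2 (2.3 equiv), THF, −78 °C; then 18, −78 to 0 °C, dark
Reagents that add atoms: none
Why: Twofold Horner–Wadsworth–Emmons olefination with the allylic phosphonate anion forms the E-configured C11=C12 and C11'=C12' bonds, and the amide base does not touch the alkenyl iodide at low temperature.

Step 14
Reactants: 11 (1S,2S,4R)-2,6,6-trimethyl-1-[(E)-2-(tributylstannyl)ethenyl]cyclohexane-1,2,4-triol; 21 (all-E)-2,15-diiodo-6,11-dimethylhexadeca-2,4,6,8,10,12,14-heptaene (3 equiv, surplus recovered)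
Product: 22 (1S,2S,4R)-1-[(1E,3E,5E,7E,9E,11E,13E,15E)-16-iodo-3,7,12-trimethylheptadeca-1,3,5,7,9,11,13,15-octaen-1-yl]-2,6,6-trimethylcyclohexane-1,2,4-triol
Conditions: Pd(PPh3)4 (5 mol %), CuI (10 mol %), CsF (2 equiv), DMF/THF, rt, argon, dark
Reagents that add atoms: none
Why: Stille coupling with retention at both alkenes forms C8'–C9', the excess of the C2-symmetric diiodide holds back the second coupling, and the polarity gap between diiodide, triol and hexaol should allow separation and recovery.

Step 15
Reactants: 13 (1R,3R,6S)-1,5,5-trimethyl-6-[(E)-2-(tributylstannyl)ethenyl]-7-oxabicyclo[4.1.0]heptan-3-ol; 22 C29 iodo-octaenyl triol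
Product: 24 (all-E,3R,5R,6S,3'R,5'S,6'S)-3,6-epoxy-5,6,5',6'-tetrahydro-β,β-carotene-5,3',5',6'-tetrol, via bridged stannane 23 (not isolated)
Conditions: Pd(PPh3)4 (10 mol %), THF, 40 °C, argon; then 22, CuI (20 mol %), CsF (2 equiv), DMF, rt, dark
Reagents that add atoms: none
Why: Proposed new method: zerovalent palladium ionises the C6–O bond of vinyl epoxide 13 from the face opposite the oxygen to an allylpalladium over C6–C7–C8, the C5 alkoxide set free takes the proton of the C3 hydroxyl, and the C3 oxygen, which sits on the face the epoxide oxygen has just left, attacks C6 anti to the metal to give 23; after 22, CuI and CsF are added the same catalyst inserts into the C9–I bond, receives C8 from tin by way of copper and forms the C8–C9 bond by reductive elimination with retention at both alkenes. The closest known reaction types are the Tsuji–Trost cycloetherification of hydroxy vinyl epoxides, a 1,2-addition with net retention, and the Stille coupling of alkenylstannanes with polyenyl iodides, whereas the transannular closure at a tetrasubstituted epoxide and the relay on a substrate that carries the stannane are not precedented. The oxygen bridge closes transannularly in the 5-exo-trig mode with respect to the allyl unit and thereby completes both oxolane rings of the 7-oxabicyclo[2.2.1]heptane at once. C6 is the only stereocentre that is re-formed, and double inversion, enforced by the C3 tether, gives it the S configuration with the bridge cis to the exo C5 hydroxyl, while C3 and C5 keep their C–O bonds. Regioselectivity for C6 over C8 is secured because the C3 oxygen can reach only C6, β-hydride loss from the allyl complex is excluded because C1 and C5 are quaternary, and allyl–stannane coupling between two molecules is held back by running the first stage in THF without copper or fluoride. The syn-allyl complex returns the E-C7=C8 bond, and room temperature, darkness and the absence of acid protect the nonaene and the tertiary allylic C6' alcohol.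

Compound list
1 | ketoisophorone (2,6,6-trimethylcyclohex-2-ene-1,4-dione) | CC1=CC(=O)CC(C)(C)C1=O | starting material
2 | (4R)-4-hydroxy-2,6,6-trimethylcyclohex-2-en-1-one | CC1=C[C@H](O)CC(C)(C)C1=O | intermediate
3 | (4R)-4-(tert-butyldimethylsilyloxy)-2,6,6-trimethylcyclohex-2-en-1-one | CC1=C[C@H](O[Si](C)(C)C(C)(C)C)CC(C)(C)C1=O | intermediate
4 | lithium (4S)-4-(tert-butyldimethylsilyloxy)-2,6,6-trimethylcyclohex-1-en-1-olate | [Li+].CC1=C([O-])C(C)(C)C[C@@H](O[Si](C)(C)C(C)(C)C)C1 | intermediate
5 | (4S)-4-(tert-butyldimethylsilyloxy)-2,6,6-trimethylcyclohex-1-en-1-yl trifluoromethanesulfonate | CC1=C(OS(=O)(=O)C(F)(F)F)C(C)(C)C[C@@H](O[Si](C)(C)C(C)(C)C)C1 | intermediate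
6 | trimethylsilylacetylene | C#C[Si](C)(C)C | starting material
7 | tert-butyldimethyl{[(1S)-3,5,5-trimethyl-4-(trimethylsilylethynyl)cyclohex-3-en-1-yl]oxy}silane | CC1=C(C#C[Si](C)(C)C)C(C)(C)C[C@@H](O[Si](C)(C)C(C)(C)C)C1 | intermediate
8 | (1S)-4-ethynyl-3,5,5-trimethylcyclohex-3-en-1-ol | CC1=C(C#C)C(C)(C)C[C@@H](O)C1 | intermediate
9 | (1R,3R,6R)-6-ethynyl-1,5,5-trimethyl-7-oxabicyclo[4.1.0]heptan-3-ol | C#C[C@@]12O[C@]1(C)C[C@H](O)CC2(C)C | intermediate
10 | (1R,2S,4R)-1-ethynyl-2,6,6-trimethylcyclohexane-1,2,4-triol | C#C[C@]1(O)C(C)(C)C[C@@H](O)C[C@]1(C)O | intermediate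
11 | (1S,2S,4R)-2,6,6-trimethyl-1-[(E)-2-(tributylstannyl)ethenyl]cyclohexane-1,2,4-triol | CCCC[Sn](CCCC)(CCCC)/C=C/[C@]1(O)C(C)(C)C[C@@H](O)C[C@]1(C)O | intermediate
12 | (1S)-3,5,5-trimethyl-4-[(E)-2-(tributylstannyl)ethenyl]cyclohex-3-en-1-ol | CC1=C(/C=C/[Sn](CCCC)(CCCC)CCCC)C(C)(C)C[C@@H](O)C1 | intermediate
13 | (1R,3R,6S)-1,5,5-trimethyl-6-[(E)-2-(tributylstannyl)ethenyl]-7-oxabicyclo[4.1.0]heptan-3-ol | CCCC[Sn](CCCC)(CCCC)/C=C/[C@@]12O[C@]1(C)C[C@H](O)CC2(C)C | intermediate
14 | but-2-yn-1-ol | CC#CCO | starting material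
15 | (E)-alkenylzirconocene chloride of the zirconium alkoxide of 14 (Zr and CH2O trans, cyclopentadienyl rings drawn σ-bonded) | Cl[Zr](C1C=CC=C1)(C1C=CC=C1)/C(C)=C/CO[Zr](Cl)(C1C=CC=C1)C1C=CC=C1 | intermediate
16 | (E)-3-iodobut-2-en-1-ol | I/C(C)=C/CO | intermediate
17 | diethyl [(E)-3-iodobut-2-en-1-yl]phosphonate | I/C(C)=C/CP(=O)(OCC)OCC | intermediate
18 | (2E,4E,6E)-2,7-dimethylocta-2,4,6-trienedial | O=C/C(C)=C/C=C/C=C(C)/C=O | starting material
19 | sodium salt of the α-carbanion of 17 | [Na+].I/C(C)=C/[CH-]P(=O)(OCC)OCC | intermediate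
20 | (2E,4E,6E,8E,10E)-11-iodo-2,7-dimethyldodeca-2,4,6,8,10-pentaenal | I/C(C)=C/C=C/C(C)=C/C=C/C=C(C)/C=O | intermediate
21 | (2E,4E,6E,8E,10E,12E,14E)-2,15-diiodo-6,11-dimethylhexadeca-2,4,6,8,10,12,14-heptaene | I/C(C)=C/C=C/C(C)=C/C=C/C=C(C)/C=C/C=C(C)/I | intermediate
22 | (1S,2S,4R)-1-[(all-E)-16-iodo-3,7,12-trimethylheptadeca-1,3,5,7,9,11,13,15-octaen-1-yl]-2,6,6-trimethylcyclohexane-1,2,4-triol | I/C(C)=C/C=C/C(C)=C/C=C/C=C(C)/C=C/C=C(C)/C=C/[C@]1(O)C(C)(C)C[C@@H](O)C[C@]1(C)O | intermediate
23 | (1S,2R,4R)-2,6,6-trimethyl-1-[(E)-2-(tributylstannyl)ethenyl]-7-oxabicyclo[2.2.1]heptan-2-ol (2-OH exo) | CCCC[Sn](CCCC)(CCCC)/C=C/[C@]12O[C@H](CC1(C)C)C[C@@]2(C)O | intermediate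
24 | (all-E,3R,5R,6S,3'R,5'S,6'S)-3,6-epoxy-5,6,5',6'-tetrahydro-β,β-carotene-5,3',5',6'-tetrol | CC(/C=C/C=C(C)/C=C/[C@]12O[C@H](CC1(C)C)C[C@@]2(C)O)=C\C=C\C=C(C)\C=C\C=C(C)\C=C\[C@]1(O)C(C)(C)C[C@@H](O)C[C@]1(C)O | target

Total step count: 15. Longest linear sequence: 10 steps (steps 1–8, 14, 15).

Steps most likely to fail

1. Step 15 (the labelled step).
- What may go wrong: the hindered tetrasubstituted epoxide may ionise too slowly. The allylpalladium may also be diverted, either by attack of the C5 alkoxide at C8 or by allyl–stannane coupling between two molecules before the bridge closes.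
- Fallback with known chemistry, from 9 back to 23: Co2(CO)8 in CH2Cl2 converts the alkyne of 9 into the hexacarbonyldicobalt epoxide complex F1. BF3·OEt2 at −78 °C opens the C6–O bond to the cobalt-stabilised propargylic cation (Nicholas reaction). Only the C3 hydroxyl can reach this cation, and only from its own face, so the bridged hexacarbonyldicobalt complex F2 forms. (NH4)2Ce(NO3)6 in acetone releases the bridged alkyne F3. PdCl2(PPh3)2/Bu3SnH then gives 23, now isolated, which enters an ordinary Stille coupling with 22 under the second-stage conditions.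

2. Step 14.
- What may go wrong: a statistical second coupling at the remaining iodide, and slow decay of the diiodide during the reaction and its recovery.
- Fallback from 17 and 18 back to 22: one equivalent of anion 19 with an excess of 18 stops at 20, now isolated, because the first olefination lowers the reactivity of the remaining aldehyde. Stille coupling of 20 with 11 gives the C25 aldehyde triol F4. N-(trimethylsilyl)imidazole masks the hydroxyls as the tris(trimethylsilyl) ether F5. Olefination with 19 gives the silylated C29 iodide F6, and TBAF buffered with acetic acid returns 22. The two chain ends then carry different functional groups at every stage.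

3. Step 10.
- What may go wrong: loss of tin by protodestannylation or oxidation, or Lewis acid-induced opening of the newly formed vinyl epoxide on the vanadium catalyst.
- Fallback from 9 to 24, with boron in place of tin and introduced after the epoxidation: pinacolborane (2.2 equiv) with Cy2BH (5 mol %) hydroborates the alkyne of 9 to the O-borylated alkenylboronate F7. Aqueous work-up frees the epoxy alkenylboronate F8. Pd(PPh3)4 in THF isomerises it to the bridged alkenylboronate F9. Addition of 22 and aqueous KOH then forms the same C8–C9 bond by Suzuki–Miyaura coupling and gives 24.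

Further compounds
F1 | step 15 | hexacarbonyldicobalt complex of the alkyne of 9 | [CH]34[Co]5(=C=O)(=C=O)(=C=O)[Co]3(=C=O)(=C=O)(=C=O)C45[C@@]12O[C@]1(C)C[C@H](O)CC2(C)C
F2 | step 15 | hexacarbonyldicobalt complex of the bridged alkyne F3 | [CH]34[Co]5(=C=O)(=C=O)(=C=O)[Co]3(=C=O)(=C=O)(=C=O)C45[C@]12O[C@H](CC1(C)C)C[C@@]2(C)O
F3 | step 15 | (1R,2R,4R)-1-ethynyl-2,6,6-trimethyl-7-oxabicyclo[2.2.1]heptan-2-ol (2-OH exo) | C#C[C@]12O[C@H](CC1(C)C)C[C@@]2(C)O
F4 | step 14 | (all-E)-2,7,11-trimethyl-13-[(1S,2S,4R)-1,2,4-trihydroxy-2,6,6-trimethylcyclohexyl]trideca-2,4,6,8,10,12-hexaenal | O=C/C(C)=C/C=C/C=C(C)/C=C/C=C(C)/C=C/[C@]1(O)C(C)(C)C[C@@H](O)C[C@]1(C)O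
F5 | step 14 | tris(trimethylsilyl) ether of F4 | O=C/C(C)=C/C=C/C=C(C)/C=C/C=C(C)/C=C/[C@]1(O[Si](C)(C)C)C(C)(C)C[C@@H](O[Si](C)(C)C)C[C@]1(C)O[Si](C)(C)C
F6 | step 14 | tris(trimethylsilyl) ether of 22 | I/C(C)=C/C=C/C(C)=C/C=C/C=C(C)/C=C/C=C(C)/C=C/[C@]1(O[Si](C)(C)C)C(C)(C)C[C@@H](O[Si](C)(C)C)C[C@]1(C)O[Si](C)(C)C
F7 | step 10 | O-(pinacolatoboryl) derivative of F8 | CC1(C)OB(/C=C/[C@@]23O[C@]2(C)C[C@H](OB4OC(C)(C)C(C)(C)O4)CC3(C)C)OC1(C)C
F8 | step 10 | (1R,3R,6S)-1,5,5-trimethyl-6-[(E)-2-(4,4,5,5-tetramethyl-1,3,2-dioxaborolan-2-yl)ethenyl]-7-oxabicyclo[4.1.0]heptan-3-ol | CC1(C)OB(/C=C/[C@@]23O[C@]2(C)C[C@H](O)CC3(C)C)OC1(C)C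
F9 | step 10 | (1S,2R,4R)-2,6,6-trimethyl-1-[(E)-2-(4,4,5,5-tetramethyl-1,3,2-dioxaborolan-2-yl)ethenyl]-7-oxabicyclo[2.2.1]heptan-2-ol | CC1(C)OB(/C=C/[C@]23O[C@H](CC2(C)C)C[C@@]3(C)O)OC1(C)C
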